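Amounts tell more here than percentages, so I first turn the solid substrate readings into millimolar. Alder loses 1.25 mM d⁻¹ up to its first reading, and elm loses 0.960 mM d⁻¹ over 50.0 h. Elm's charge is 1.54 times alder's, yet elm loses less per day. I therefore take the loss in millimolar per day as independent of the charge while solid remains, a nearly zero-order feed.

| flask | solid substrate | partner | reagent | remark | time |
|---|---|---|---|---|---|
| elm | 20 mM | 22 mM | 80 mM | the very flask that is asked about, followed so far |  |
| alder | 13 mM | 22 mM | 80 mM | run made earlier |  |
| flask | 20 mM | 22.0 mM | 80.0 mM |  | 10 d |

elm run (percent of the solid substrate charged)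

| time / h | target / % | solid substrate / % | open intermediate / % |
|---|---|---|---|
| 10.0 | 0 | 96 | 4 |
| 20.0 | 0 | 95 | 0 |
| 30.0 | 1 | 91 | 3 |
| 40.0 | 0 | 92 | 0 |
| 50.0 | 1 | 90 | 3 |

alder run (percent of the solid substrate charged)

| time / d | target / % | solid substrate / % | open intermediate / % |
|---|---|---|---|
| 1.25 | 0 | 88 | 2 |
| 3.00 | 1 | 74 | 7 |
| 4.00 | 2 | 67 | 9 |
| 6.00 | 7 | 53 | 11 |
| 8.00 | 12 | 39 | 8 |

(scatter of a reading: 1.5 percentage points)

- solid substrate is a solid; its amount is given per volume of the solution
- what may be going on: reagent + partner -> second intermediate; target <-> isomer of the product; target -> over-reaction product; starting material + reagent -> open intermediate; open intermediate + second intermediate -> target; solid substrate <-> starting material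
- at the start none of the solid substrate is in solution

- how much target the flask holds at 10 d, in percent of the solid substrate charged
- how much solid substrate the flask holds at 10 d, in percent of the solid substrate charged (only what is still solid)
- how much open intermediate the flask holds at 10 d, in percent of the solid substrate charged
- how much isomer of the product the flask holds at 10 d, in percent of the solid substrate charged

Then I ask how this rate drifts. From 3.00 d to 8.00 d alder loses 0.910 mM d⁻¹, and this late pace, the millimolar of solid lost per day after the opening days, is what I carry. At that pace the flask's charge lasts 22.0 d, longer than the 10 d asked, so solid should remain throughout.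

Two extreme flasks are easy to reckon. Held at the opening rate, the flask keeps 37.6% of its solid; held at the late pace from the start, it keeps 54.5%. I expect the flask to start near the first rate and slow toward the second, as alder's readings do, so I place it between them. Alder has the same partner and reagent charges and still holds solid at its last reading, so I take its 7.93 mM lost by 8.00 d and add the late pace for the remaining time, which by my reckoning leaves 51.2%, nearer the slow extreme.

The forecast, close to my figure, says 52% solid, 10.5% target, 3.5% open intermediate and 9% isomer of the product, on the ground: “Dissolution therefore looks zero-order, independent of the charge.”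

The flask gives 51.7% solid, 10.4% target, 6.77% open intermediate and 12.1% isomer of the product.

    reagent + partner → second intermediate (k = 0.104 M⁻¹ h⁻¹)
    target ⇌ isomer of the product (K = 2.61, k = 0.0169 h⁻¹)
    target → over-reaction product (k = 0.00187 h⁻¹)
    starting material + reagent → open intermediate (k = 0.167 M⁻¹ h⁻¹)
    open intermediate + second intermediate → target (k = 1.81 M⁻¹ h⁻¹)
    solid substrate ⇌ starting material, rate k6*(cs6 - [starting material]) while solid is left; crystals form when [starting material] > cs6 (solubility = 9.80 mM, k = 0.00549 h⁻¹)

From 5.00 d to 10 d the flask loses solid at 0.878 mM d⁻¹ on average, close to the late pace of 0.910 mM d⁻¹ read from alder. A neighbouring flask with 140 mM of reagent keeps 47.1% solid at 10 d against the flask's 51.7%, and its starting material stands at 11.0% against the flask's 17.0%. The dissolution term gives the flask 0.843 mM d⁻¹ at 10 d, and the neighbour 1.00 mM d⁻¹, above the late pace.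

The runs are simulated on assumed constants; the scatter is artificial.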